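**Retrosynthetic overview**
1. Target 13 is the (2R,3R)-trans dihydroflavonol 3-methyl ether; the two phenols of ring B are freed last from bis(benzyl ether) 12.
2. Ring C (O1–C2–C3–C4–C4a–C8a) is the only ring made in the route and is closed last, at C4–C3: the azomethine carbon of an aryl aldehyde hydrazone (C4, on ring A ortho to O1) attacks the O-methyl oxocarbenium ion of C3 released from a dimethyl acetal; hydrolysis then gives the C4 ketone.
3. Enabling feature: the α-methoxy ketone C4(=O)–C3(H)(OMe) of ring C. C3 already carries its methoxy oxygen, so it can travel as CH(OMe)2 and keep one OMe on ionisation; C4, bonded only to ring A and C3, can travel as ArCH=N–NR2, an acyl anion equivalent.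
4. O1–C2 is made before that by Mitsunobu inversion of (S)-α-hydroxy acetal 7 with salicylaldehyde 2; C2 comes from asymmetric transfer hydrogenation of α-keto acetal 6, and C3 is set in the ring closure under control of C2.
5. Ring A comes from 3,4,5-trimethoxyphenol (1); ring B with C2 and C3 comes from methyl 3,5-dihydroxy-4-methoxybenzoate (3).

Key step: step 8

Assumption: the two stereodescriptors of the SMILES are read as (2R,3R), which places the C2 aryl group and the C3 methoxy group trans on ring C; compounds 1 and 3 are taken as commercial.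

**Step 1**
Reactants: 1 3,4,5-trimethoxyphenol
Product: 2 2-hydroxy-4,5,6-trimethoxybenzaldehyde
Conditions: MgCl2, Et3N, (CH2O)n, MeCN, reflux; then 1 M aq. HCl
Reagents that add atoms: paraformaldehyde (formaldehyde), C=O
Why: Magnesium phenoxide-directed ortho-formylation (Casnati–Skattebøl reaction) should deliver formaldehyde to one of the two equivalent positions ortho to the phenol, a second equivalent of formaldehyde oxidising the benzylic alkoxide to the aldehyde.

**Step 2**
Reactants: 3 methyl 3,5-dihydroxy-4-methoxybenzoate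
Product: 4 methyl 3,5-bis(benzyloxy)-4-methoxybenzoate
Conditions: BnBr (2.2 equiv), K2CO3, DMF, 60 °C
Reagents that add atoms: benzyl bromide, BrCc1ccccc1
Why: Williamson etherification of both phenols should proceed cleanly, the benzyl ethers being stable to every later step and removable by hydrogenolysis at the end.

**Step 3**
Reactants: 4 methyl 3,5-bis(benzyloxy)-4-methoxybenzoate
Product: 5 1-[3,5-bis(benzyloxy)-4-methoxyphenyl]-2-(methylsulfinyl)ethan-1-one (racemic at sulfur)
Conditions: NaH, DMSO, THF, 0 °C to rt (2.2 equiv of NaCH2S(O)CH3); then cold aq. HCl to pH 4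
Reagents that add atoms: dimethyl sulfoxide (as its sodium salt NaCH2S(O)CH3), CS(C)=O
Why: Claisen-type acylation of dimsyl sodium by a non-enolisable aryl ester should stop at the β-keto sulfoxide, because the second equivalent of base converts the product into its unreactive enolate.

**Step 4**
Reactants: 5 1-[3,5-bis(benzyloxy)-4-methoxyphenyl]-2-(methylsulfinyl)ethan-1-one
Product: 6 1-[3,5-bis(benzyloxy)-4-methoxyphenyl]-2,2-dimethoxyethan-1-one
Conditions: I2 (0.6 equiv), MeOH, reflux
Reagents that add atoms: methanol, CO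
Why: Iodine-promoted Pummerer-type methanolysis of a β-keto sulfoxide is a known route to α-keto dimethyl acetals, the sulfur leaving as dimethyl disulfide and the aryl ketone remaining free.

**Step 5**
Reactants: 6 1-[3,5-bis(benzyloxy)-4-methoxyphenyl]-2,2-dimethoxyethan-1-one
Product: 7 (1S)-1-[3,5-bis(benzyloxy)-4-methoxyphenyl]-2,2-dimethoxyethan-1-ol
Conditions: RuCl[(R,R)-TsDPEN](p-cymene) (1 mol%), HCO2H/Et3N (5:2), 30 °C
Reagents that add atoms: none
Why: Noyori asymmetric transfer hydrogenation of an aryl ketone should set the carbinol centre through the aryl CH/π contact with the arene ligand; the (R,R) catalyst is expected to give the (S) alcohol here, the same spatial sense as for acetophenone with the descriptor changed by the priority of CH(OMe)2.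

**Step 6**
Reactants: 7 (1S)-1-[3,5-bis(benzyloxy)-4-methoxyphenyl]-2,2-dimethoxyethan-1-ol; 2 2-hydroxy-4,5,6-trimethoxybenzaldehyde
Product: 8 2-{(1R)-1-[3,5-bis(benzyloxy)-4-methoxyphenyl]-2,2-dimethoxyethoxy}-4,5,6-trimethoxybenzaldehyde
Conditions: PPh3, DIAD, toluene, 0 °C to rt
Reagents that add atoms: none
Why: Mitsunobu etherification with the acidic, hydrogen-bonded salicylaldehyde phenol should form O1–C2 by SN2 inversion (S to R), the flanking acetal disfavouring ionisation of the benzylic oxyphosphonium ion and offering no acidic β-hydrogen for elimination.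

**Step 7**
Reactants: 8 2-{(1R)-1-[3,5-bis(benzyloxy)-4-methoxyphenyl]-2,2-dimethoxyethoxy}-4,5,6-trimethoxybenzaldehyde
Product: 9 (E)-1-(2-{(1R)-1-[3,5-bis(benzyloxy)-4-methoxyphenyl]-2,2-dimethoxyethoxy}-4,5,6-trimethoxyphenyl)-N-(pyrrolidin-1-yl)methanimine (the 1-aminopyrrolidine hydrazone of 8)
Conditions: 1-aminopyrrolidine (1.2 equiv), MgSO4, CH2Cl2, rt
Reagents that add atoms: 1-aminopyrrolidine, NN1CCCC1
Why: Condensation of an aryl aldehyde with an N,N-dialkylhydrazine should give the (E)-hydrazone without acid, so the acetal and the C2 centre are untouched.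

**Step 8**
Reactants: 9 the 1-aminopyrrolidine hydrazone of 8
Product: 12 (2R,3R)-2-[3,5-bis(benzyloxy)-4-methoxyphenyl]-3,5,6,7-tetramethoxychroman-4-one, via O-methyl oxocarbenium triflate 10 (not isolated), via cyclised ketone hydrazone 11 (not isolated)
Conditions: TMSOTf (2 equiv), CH2Cl2 (0.01 M), −78 to −30 °C; then sat. aq. oxalic acid, THF, rt
Reagents that add atoms: water, O
Why: Proposed new method: TMSOTf should ionise the dimethyl acetal of 9 to the O-methyl oxocarbenium ion 10 at C3, which is captured by the azomethine carbon C4 of the aldehyde N,N-dialkylhydrazone acting as an aza-enamine; loss of the C4 proton from the diazenium ion gives ketone hydrazone 11, and aqueous oxalic acid then releases the C4 ketone, so the step is a formal intramolecular hydroacylation of an oxocarbenium ion. The closest known reaction types are C-attack of aldehyde N,N-dialkylhydrazones on iminium ions, Vilsmeier reagents, acid anhydrides and Lewis acid-activated aldehydes (aza-enamine umpolung), and Lewis acid-mediated acetal cyclisations of the Mukaiyama and Prins type. Ring C closes in a 6-(enolexo)-exo-trig mode, with both the C=N and the C=O+ bonds outside the new six-membered ring. The new stereocentre C3 is controlled by C2: a chair-like transition state with the C2 aryl group equatorial, and equilibration of C3 (α to the C4 hydrazonium and later the ketone) during the acidic hydrolysis, should both favour the 2,3-trans diequatorial isomer, while C2 is not enolisable and keeps its configuration. The step needs chemoselectivity for attack through C4 over Friedel–Crafts attack by C8 of ring A (which would close a five-membered ring) and over proton loss from C2 to an enol ether; the higher nucleophilicity of the pyrrolidine-derived aza-enamine, the six-membered transition state, low temperature and the absence of added base are expected to secure it.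

**Step 9**
Reactants: 12 (2R,3R)-2-[3,5-bis(benzyloxy)-4-methoxyphenyl]-3,5,6,7-tetramethoxychroman-4-one
Product: 13 (2R,3R)-2-(3,5-dihydroxy-4-methoxyphenyl)-3,5,6,7-tetramethoxychroman-4-one
Conditions: H2 (1 atm), 10% Pd/C, EtOAc/MeOH, rt
Reagents that add atoms: none
Why: Hydrogenolysis of the two benzyl aryl ethers under neutral conditions should leave the conjugated aryl ketone and the cyclic C2–O1 ether intact and cannot epimerise C2 or C3.

**Compound list**
1 | 3,4,5-trimethoxyphenol | COc1cc(O)cc(OC)c1OC | starting material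
2 | 2-hydroxy-4,5,6-trimethoxybenzaldehyde | COc1cc(O)c(C=O)c(OC)c1OC | intermediate
3 | methyl 3,5-dihydroxy-4-methoxybenzoate | COC(=O)c1cc(O)c(OC)c(O)c1 | starting material
4 | methyl 3,5-bis(benzyloxy)-4-methoxybenzoate | COC(=O)c1cc(OCc2ccccc2)c(OC)c(OCc2ccccc2)c1 | intermediate
5 | 1-[3,5-bis(benzyloxy)-4-methoxyphenyl]-2-(methylsulfinyl)ethan-1-one (racemic at sulfur) | CS(=O)CC(=O)c1cc(OCc2ccccc2)c(OC)c(OCc2ccccc2)c1 | intermediate
6 | 1-[3,5-bis(benzyloxy)-4-methoxyphenyl]-2,2-dimethoxyethan-1-one | COC(OC)C(=O)c1cc(OCc2ccccc2)c(OC)c(OCc2ccccc2)c1 | intermediate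
7 | (1S)-1-[3,5-bis(benzyloxy)-4-methoxyphenyl]-2,2-dimethoxyethan-1-ol | O[C@H](C(OC)OC)c1cc(OCc2ccccc2)c(OC)c(OCc2ccccc2)c1 | intermediate
8 | 2-{(1R)-1-[3,5-bis(benzyloxy)-4-methoxyphenyl]-2,2-dimethoxyethoxy}-4,5,6-trimethoxybenzaldehyde | COc1cc(O[C@@H](C(OC)OC)c2cc(OCc3ccccc3)c(OC)c(OCc3ccccc3)c2)c(C=O)c(OC)c1OC | intermediate
9 | (E)-1-(2-{(1R)-1-[3,5-bis(benzyloxy)-4-methoxyphenyl]-2,2-dimethoxyethoxy}-4,5,6-trimethoxyphenyl)-N-(pyrrolidin-1-yl)methanimine | COc1cc(O[C@@H](C(OC)OC)c2cc(OCc3ccccc3)c(OC)c(OCc3ccccc3)c2)c(/C=N/N2CCCC2)c(OC)c1OC | intermediate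
10 | O-methyl oxocarbenium triflate from 9: {(2R)-2-[3,5-bis(benzyloxy)-4-methoxyphenyl]-2-[3,4,5-trimethoxy-2-((E)-(pyrrolidin-1-ylimino)methyl)phenoxy]ethylidene}(methyl)oxonium trifluoromethanesulfonate | C[O+]=C[C@H](Oc1cc(OC)c(OC)c(OC)c1/C=N/N1CCCC1)c1cc(OCc2ccccc2)c(OC)c(OCc2ccccc2)c1.[O-]S(=O)(=O)C(F)(F)F | intermediate
11 | (2R,3S)-2-[3,5-bis(benzyloxy)-4-methoxyphenyl]-3,5,6,7-tetramethoxy-N-(pyrrolidin-1-yl)chroman-4-imine (2,3-trans; descriptor at C3 changed by priority only) | COc1cc2c(c(OC)c1OC)C(=NN1CCCC1)[C@H](OC)[C@@H](c1cc(OCc3ccccc3)c(OC)c(OCc3ccccc3)c1)O2 | intermediate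
12 | (2R,3R)-2-[3,5-bis(benzyloxy)-4-methoxyphenyl]-3,5,6,7-tetramethoxychroman-4-one | COc1cc2c(c(OC)c1OC)C(=O)[C@H](OC)[C@@H](c1cc(OCc3ccccc3)c(OC)c(OCc3ccccc3)c1)O2 | intermediate
13 | (2R,3R)-2-(3,5-dihydroxy-4-methoxyphenyl)-3,5,6,7-tetramethoxychroman-4-one | COc1cc2c(c(OC)c1OC)C(=O)[C@H](OC)[C@@H](c1cc(O)c(OC)c(O)c1)O2 | target

**Step count**
Total: 9 steps. Longest linear sequence: 8 steps (steps 2 to 9, from 3).

**Steps most likely to fail**

Step 8 (proposed new method). What may go wrong:
- the oxocarbenium ion may be captured by C8 of ring A instead of by C4;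
- it may lose the C2 proton to give an enol ether, which would erode the C2 configuration;
- the Lewis acid may tie up the aza-enamine nitrogen so that no cyclisation occurs.

Fallback, forming the same bond by known radical chemistry, from 8 back to 12: bromodimethylborane (CH2Cl2, −78 °C) should cleave one acetal methoxy group of 8 to the α-bromo ether 2-{(1R)-1-[3,5-bis(benzyloxy)-4-methoxyphenyl]-2-bromo-2-methoxyethoxy}-4,5,6-trimethoxybenzaldehyde F1, not isolated. Benzeneselenol and iPr2NEt added to the same flask should convert it into the O,Se-acetal 2-{(1R)-1-[3,5-bis(benzyloxy)-4-methoxyphenyl]-2-methoxy-2-(phenylselanyl)ethoxy}-4,5,6-trimethoxybenzaldehyde F2. Slow addition of Bu3SnH and AIBN in benzene at 80 °C should generate the α-methoxyalkyl radical at C3, which closes 6-exo-trig onto the aldehyde carbonyl to give (2R)-2-[3,5-bis(benzyloxy)-4-methoxyphenyl]-3,5,6,7-tetramethoxychroman-4-ol F3 as a mixture at C3 and C4. Dess–Martin oxidation, followed by brief treatment with catalytic TsOH in CHCl3 to equilibrate C3 to the trans isomer, rejoins the route at 12.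

Step 6. What may go wrong: displacement at the hindered benzylic carbinol next to the acetal may be slow, allowing partial ionisation of the oxyphosphonium ion and loss of enantiopurity, or alkylation of the reduced azodicarboxylate instead of the phenol.

Fallback, separating activation from displacement, from 7 back to 8: MsCl and Et3N (CH2Cl2, −20 °C) should give (1S)-1-[3,5-bis(benzyloxy)-4-methoxyphenyl]-2,2-dimethoxyethyl methanesulfonate F4. This is displaced with inversion by the caesium phenoxide of 2 (Cs2CO3, DMF, 40 °C), a free and more nucleophilic anion than the Mitsunobu ion pair, to give 8.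

Step 4. What may go wrong: the Pummerer-type methanolysis may stop at the α-methoxy sulfide stage, or the hydrogen iodide formed may cleave benzyl ethers in refluxing methanol.

Fallback, a stepwise route through the free glyoxal, from 5 back to 6: aqueous HCl in DMSO at rt should rearrange 5 to the hemithioacetal 1-[3,5-bis(benzyloxy)-4-methoxyphenyl]-2-hydroxy-2-(methylsulfanyl)ethan-1-one F5. Cu(OAc)2·H2O in CHCl3 should strip the thiol to give 2-[3,5-bis(benzyloxy)-4-methoxyphenyl]-2-oxoacetaldehyde F6 (handled as its hydrate). HC(OMe)3 in MeOH with catalytic TsOH should then acetalise only the aldehyde carbon to give 6.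

**Further compounds**
F1 | step 8 | 2-{(1R)-1-[3,5-bis(benzyloxy)-4-methoxyphenyl]-2-bromo-2-methoxyethoxy}-4,5,6-trimethoxybenzaldehyde (mixture at the bromo carbon, not isolated) | COc1cc(O[C@@H](C(Br)OC)c2cc(OCc3ccccc3)c(OC)c(OCc3ccccc3)c2)c(C=O)c(OC)c1OC
F2 | step 8 | 2-{(1R)-1-[3,5-bis(benzyloxy)-4-methoxyphenyl]-2-methoxy-2-(phenylselanyl)ethoxy}-4,5,6-trimethoxybenzaldehyde (mixture at the selenoacetal carbon) | COc1cc(O[C@@H](C(OC)[Se]c2ccccc2)c2cc(OCc3ccccc3)c(OC)c(OCc3ccccc3)c2)c(C=O)c(OC)c1OC
F3 | step 8 | (2R)-2-[3,5-bis(benzyloxy)-4-methoxyphenyl]-3,5,6,7-tetramethoxychroman-4-ol (mixture at C3 and C4) | COc1cc2c(c(OC)c1OC)C(O)C(OC)[C@@H](c1cc(OCc3ccccc3)c(OC)c(OCc3ccccc3)c1)O2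
F4 | step 6 | (1S)-1-[3,5-bis(benzyloxy)-4-methoxyphenyl]-2,2-dimethoxyethyl methanesulfonate | CS(=O)(=O)O[C@H](C(OC)OC)c1cc(OCc2ccccc2)c(OC)c(OCc2ccccc2)c1
F5 | step 4 | 1-[3,5-bis(benzyloxy)-4-methoxyphenyl]-2-hydroxy-2-(methylsulfanyl)ethan-1-one (racemic) | CSC(O)C(=O)c1cc(OCc2ccccc2)c(OC)c(OCc2ccccc2)c1
F6 | step 4 | 2-[3,5-bis(benzyloxy)-4-methoxyphenyl]-2-oxoacetaldehyde | O=CC(=O)c1cc(OCc2ccccc2)c(OC)c(OCc2ccccc2)c1
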